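## Retrosynthetic overview
1. The target is read as (2R,3R), 2,3-trans. Cut C3–OH: anti-selective O-transfer to the enol ether of the (2S)-flavanone, the chemical counterpart of flavanone 3-hydroxylase.
2. Cut O1–C2 of the (2S)-flavanone: catalytic enantioselective 6-endo-trig oxa-Michael closure of the unprotected 2',6'-dihydroxychalcone, the counterpart of chalcone isomerase. Closure and oxygenation run as one telescoped operation.
3. Cut Cα=Cβ of the chalcone: Claisen–Schmidt condensation of 4-O-prenylphloroacetophenone with 4-hydroxybenzaldehyde, without protecting groups.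
4. Cut the prenyl ether: O-alkylation of the only non-chelated OH of phloroacetophenone.
5. Ring order: rings A and B are bought as arenes. Ring C is the only ring made, and it is closed in the last step.

Of the quinidine- and quinine-derived thioureas, the one that gives the (2S)-flavanone is used in step 3; the sense is checked on the first run by chiral HPLC and circular dichroism.

## Route

Step 1
Reactants: 1 2,4,6-trihydroxyacetophenone (phloroacetophenone); 2 prenyl bromide (1-bromo-3-methylbut-2-ene)
Product: 3 1-[2,6-dihydroxy-4-(3-methylbut-2-enyloxy)phenyl]ethanone (4-O-prenylphloroacetophenone)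
Conditions: K2CO3 (1.05 equiv), 2 (1.0 equiv), acetone, reflux, 6 h, N2
Reagents that add atoms: none
Why: Williamson ether synthesis (SN2), in which the 4-OH is the most acidic and the only non-chelated hydroxyl (the 2- and 6-OH are hydrogen-bonded to the acetyl C=O), so one equivalent of weak base and halide alkylates it preferentially, minor C-prenylated and bis-alkylated products being removed by chromatography; no stereocentre is formed.

Step 2
Reactants: 3 4-O-prenylphloroacetophenone; 4 4-hydroxybenzaldehyde
Product: 5 (E)-1-[2,6-dihydroxy-4-(3-methylbut-2-enyloxy)phenyl]-3-(4-hydroxyphenyl)prop-2-en-1-one (2',6',4-trihydroxy-4'-prenyloxychalcone)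
Conditions: KOH (50% aq, 15 equiv), EtOH, 0 °C → rt, 72 h, Ar; poured into ice/dilute HCl (pH 4–5, 0 °C); crystallised from EtOAc/hexane, no silica
Reagents that add atoms: none
Why: Claisen–Schmidt (crossed aldol) condensation with one enolisable ketone and one non-enolisable aldehyde, in which E1cB dehydration gives the conjugated (E)-enone, strong base holds the product as the ring-open chalcone polyanion, and cold acidification releases the chalcone faster than it can cyclise, so that no racemic flavanone enters the next step; no stereocentre is formed.

Step 3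
Reactants: 5 2',6',4-trihydroxy-4'-prenyloxychalcone
Product: 10 7-prenyloxyaromadendrin [(2R,3R)-3,5-dihydroxy-2-(4-hydroxyphenyl)-7-(3-methylbut-2-enyloxy)chroman-4-one], via (2S)-7-O-prenylnaringenin 6 (not isolated), via tris-TMS flav-3-ene enol ether 7 (not isolated), via siloxy-oxirane 8 (not isolated), via tris-TMS dihydroflavonol 9 (not isolated)
Conditions: a) N-[3,5-bis(trifluoromethyl)phenyl]thiourea of 9-amino-9-deoxy-epi-quinidine or -epi-quinine (10 mol %, whichever pseudoenantiomer leads to the (2S)-flavanone), PhMe/CH2Cl2 4:1, −20 °C, 72 h; cold aq citric acid wash, dry (Na2SO4); b) Et3N (6 equiv), TMSOTf (4 equiv), −78 → 0 °C, 1 h; pentane, filter, evaporate; c) 2-(phenylsulfonyl)-3-phenyloxaziridine (1.15 equiv), CH2Cl2, 0 °C → rt, dark; d) citric acid (cat.), MeOH, rt, 30 min; recrystallise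
Reagents that add atoms: 2-(phenylsulfonyl)-3-phenyloxaziridine, O=S(=O)(c1ccccc1)N1OC1c1ccccc1 (gives the C3 oxygen of 10); TMSOTf, C[Si](C)(C)OS(=O)(=O)C(F)(F)F (gives the silyl groups of 7, 8 and 9, none of which remains in 10)
Why: Proposed new method: a protecting-group-free chemical relay of chalcone isomerase and flavanone 3-hydroxylase, in which (a) the quinuclidine nitrogen deprotonates one of the two homotopic, acidic ortho-OH groups while the thiourea N–H bonds and the remaining chelated OH polarise the enone, so that the 6-endo-trig oxa-Michael addition takes place inside a chiral ion pair and sets C2 under kinetic control (the hydrogen bond kept by the 5-OH makes closure strongly downhill, and the uncatalysed closure is negligible in an apolar solvent at −20 °C), (b) soft enolisation with TMSOTf/Et3N silylates both phenols and gives the enol ether without ever forming the free enolate whose E1cB ring opening would racemise C2, (c) Rubottom-type O-transfer from the N-sulfonyloxaziridine, which does not epoxidise an unactivated trisubstituted alkene at room temperature, reaches the electron-rich enol ether from the face anti to the pseudo-equatorial 2-aryl group and sets C3 trans to C2 (also the thermodynamically preferred diequatorial isomer), the oxirane collapsing by silyl shift to the 3-silyloxy ketone, and (d) mild methanolysis strips all three silyl groups; the closest known reaction types are the cinchona-thiourea-catalysed intramolecular oxa-Michael cyclisation of 2'-hydroxychalcones and the Rubottom oxidation of flavanone silyl enol ethers.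

## Compound list
1 | 2,4,6-trihydroxyacetophenone (phloroacetophenone) | CC(=O)c1c(O)cc(O)cc1O | starting material
2 | prenyl bromide (1-bromo-3-methylbut-2-ene) | CC(C)=CCBr | starting material
3 | 1-[2,6-dihydroxy-4-(3-methylbut-2-enyloxy)phenyl]ethanone | CC(=O)c1c(O)cc(OCC=C(C)C)cc1O | intermediate
4 | 4-hydroxybenzaldehyde | O=Cc1ccc(O)cc1 | starting material
5 | (E)-1-[2,6-dihydroxy-4-(3-methylbut-2-enyloxy)phenyl]-3-(4-hydroxyphenyl)prop-2-en-1-one | CC(C)=CCOc1cc(O)c(C(=O)/C=C/c2ccc(O)cc2)c(O)c1 | intermediate
6 | (2S)-5-hydroxy-2-(4-hydroxyphenyl)-7-(3-methylbut-2-enyloxy)chroman-4-one, (2S)-7-O-prenylnaringenin | CC(C)=CCOc1cc(O)c2c(c1)O[C@H](c1ccc(O)cc1)CC2=O | intermediate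
7 | (2S)-7-(3-methylbut-2-enyloxy)-4,5-bis(trimethylsilyloxy)-2-[4-(trimethylsilyloxy)phenyl]-2H-chromene | CC(C)=CCOc1cc(O[Si](C)(C)C)c2c(c1)O[C@H](c1ccc(O[Si](C)(C)C)cc1)C=C2O[Si](C)(C)C | intermediate
8 | 3,4-epoxide of 7, (2R,3R,4R) in flavan numbering, oxirane oxygen on the face opposite the 2-aryl group (the arrangement at C2 is unchanged; the descriptor switches because C3 gains priority) | CC(C)=CCOc1cc(O[Si](C)(C)C)c2c(c1)O[C@H](c1ccc(O[Si](C)(C)C)cc1)[C@H]3O[C@]32O[Si](C)(C)C | intermediate
9 | (2R,3R)-7-(3-methylbut-2-enyloxy)-3,5-bis(trimethylsilyloxy)-2-[4-(trimethylsilyloxy)phenyl]chroman-4-one | CC(C)=CCOc1cc(O[Si](C)(C)C)c2c(c1)O[C@H](c1ccc(O[Si](C)(C)C)cc1)[C@@H](O[Si](C)(C)C)C2=O | intermediate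
10 | 7-prenyloxyaromadendrin, (2R,3R)-3,5-dihydroxy-2-(4-hydroxyphenyl)-7-(3-methylbut-2-enyloxy)chroman-4-one | CC(C)=CCOc1cc(O)c2c(c1)O[C@H](c1ccc(O)cc1)[C@@H](O)C2=O | target

## Step count and risks
Total step count: 3. Three products are isolated. Step 3 is one telescoped operation of four stages, and 6–9 are not purified.
Longest linear sequence: 3 steps (1 → 3 → 5 → 10).

The steps most likely to fail are, in order, step 3, step 2 and step 1.

**The last step (step 3) is the riskiest.**
- The free 4-OH of 5 is nearly as acidic as the ortho-OH groups. It can occupy the catalyst and lower both rate and enantioselectivity.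
- Enol ether 7 lies uphill of its ring-opened silyl ether isomer, so stray Lewis acid or light could open it and erode C2.
- Excess oxidant could attack the prenyl alkene.

The fallback sets out from 5 and comes back at 6. Chalcone 5 is closed without chiral information (NaOAc, EtOH, reflux) to racemic 7-O-prenylnaringenin F1. The racemate is then resolved kinetically by asymmetric transfer hydrogenation: RuCl(p-cymene)[(R,R)-TsDPEN] (1 mol %), HCO2H/Et3N 5:2, EtOAc, rt, stopped near 55% conversion. The (2R)-ketone is the matched substrate and is reduced to the cis alcohol (2R,4R)-2-(4-hydroxyphenyl)-7-(3-methylbut-2-enyloxy)chromane-4,5-diol F2, which is removed by chromatography. The slow-reacting (2S)-ketone 6 is recovered in high enantiomeric purity. The prenyl alkene is inert to this carbonyl-selective catalyst. Isolated 6 then enters stage b of step 3. The ring closure stays the same bond-forming event, but the absolute configuration now comes from a resolution and not from the closure.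

**The condensation (step 2) may stall.** In strong base the ketone is a dianion and the aldehyde a phenoxide, so both partners are deactivated.

The fallback sets out from 3 and 4 and comes back at 5. Aldehyde 4 is masked with 3,4-dihydro-2H-pyran (PPTS cat., CH2Cl2, rt) as 4-(tetrahydro-2H-pyran-2-yloxy)benzaldehyde F3, which stays a neutral, electrophilic aldehyde in base. Condensation of F3 with 3 (Ba(OH)2·8H2O or KOH, MeOH, 40 °C, cold acidic work-up) gives (E)-1-[2,6-dihydroxy-4-(3-methylbut-2-enyloxy)phenyl]-3-[4-(tetrahydro-2H-pyran-2-yloxy)phenyl]prop-2-en-1-one F4. PPTS in MeOH at rt removes the acetal without touching the prenyl ether and gives 5, which is crystallised as before.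

**The alkylation (step 1) can leak into by-products.** The phloroglucinol anion is ambident, so C-prenylation and double alkylation compete.

The fallback sets out from 1 and comes back at 3. A Mitsunobu etherification uses 3-methylbut-2-en-1-ol (CC(C)=CCO), PPh3 and DIAD in THF at 0 °C → rt. No free phenoxide is present. Only the most acidic, non-chelated 4-OH protonates the betaine and is alkylated on oxygen by the alkoxyphosphonium ion, so the electrophile, the mechanism and the selectivity basis all change. No new compound is made (F0).

## Further compounds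
F1 | step 3 | racemic 5-hydroxy-2-(4-hydroxyphenyl)-7-(3-methylbut-2-enyloxy)chroman-4-one (racemic 7-O-prenylnaringenin) | CC(C)=CCOc1cc(O)c2c(c1)OC(c1ccc(O)cc1)CC2=O
F2 | step 3 | (2R,4R)-2-(4-hydroxyphenyl)-7-(3-methylbut-2-enyloxy)chromane-4,5-diol | CC(C)=CCOc1cc(O)c2c(c1)O[C@@H](c1ccc(O)cc1)C[C@H]2O
F3 | step 2 | 4-(tetrahydro-2H-pyran-2-yloxy)benzaldehyde (racemic acetal) | O=Cc1ccc(OC2CCCCO2)cc1
F4 | step 2 | (E)-1-[2,6-dihydroxy-4-(3-methylbut-2-enyloxy)phenyl]-3-[4-(tetrahydro-2H-pyran-2-yloxy)phenyl]prop-2-en-1-one (racemic acetal) | CC(C)=CCOc1cc(O)c(C(=O)/C=C/c2ccc(OC3CCCCO3)cc2)c(O)c1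
F0 | step 1 | none | none
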